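16.6% of target at the first reading of the beta run, made with 1.5 equiv of partner, is the number I start from.

| flask | starting material | partner | second substrate | remark | time |
|---|---|---|---|---|---|
| epsilon | 1 M | 0.75 equiv | 0.50 equiv | run made earlier |  |
| gamma | 1 M | 1.1 equiv | 0.50 equiv | run made earlier |  |
| beta | 1 M | 1.5 equiv | 1 equiv | run made earlier |  |
| flask | 1.0 M | 1.50 equiv | 0.500 equiv |  | 8.0 d |

- epsilon (time / d: target / %, starting material / %): 0.0833: 9.6, 87.9; 0.208: 6.2, 88.7; 0.500: 1.5, 88.2; 1.25: 0.4, 81.2; 3.00: 0, 68.3; 8.00: 0.4, 54.8
- gamma (time / d: target / %, starting material / %): 0.0833: 14.5, 84.0; 0.208: 9.5, 84.0; 0.500: 2.1, 87.1; 1.25: 0.9, 79.7; 3.00: 0, 67.6; 8.00: 0, 53.7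
- beta (time / d: target / %, starting material / %): 0.0833: 16.6, 77.5; 0.250: 9.1, 77.8; 0.833: 1.1, 71.8; 2.50: 0, 48.4; 8.00: 0, 22.7

(each reading ± 0.5 percentage points)

- the analysis behind the earlier runs scatters by 0.5 percentage points, standard deviation

* the best time, 8.0 d at the latest, for target
* the amount of target, in percent of the starting material charged, at that time
* the first time at which target reaches 12%, in the same percent

I build this flask one process at a time. The main step, starting material plus partner to target, takes one partner for each target, and this flask charges 1.50 equiv of partner, so the first ceiling is the whole of the starting material. Next comes a loss of partner elsewhere: in the beta run starting material has fallen by 22.5% at 0.0833 d and still reads 77.8% at 0.250 d, so the ceiling drops to about that fall. Then target itself goes: the beta run reads 9.1% at 0.250 d while starting material holds, and what stands at the first reading is less than what was consumed. The slow loss of starting material runs over days, so I leave it out of the peak, although this flask has half the second substrate of the beta run.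

What remains is one reading. The beta run gives 11.1% for the partner yield, the target at the first reading per equivalent of partner charged, a selectivity read at one moment. The epsilon and gamma runs read 12.8% and 13.2%, but I take the beta value, whose partner charge equals this flask's. My reckoning for this flask is therefore a peak of 16.6%, near the first reading.

The forecast differs: 19% at 0.055 d, reaching the asked level at 0.4 h, with the caution “The early rise was not sampled, so timing is uncertain.”

The flask peaks at 17.5% at 0.0841 d and reaches the asked level at 0.653 h, both times later than the forecast's.

    starting material + partner ⇌ target (K = 0.520 M⁻¹, k = 0.190 M⁻¹ h⁻¹)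
    second substrate + partner → second product (k = 0.00760 M⁻¹ h⁻¹)
    starting material + second substrate → cross product (k = 0.0170 M⁻¹ h⁻¹)
    partner → decomposed reagent (k = 0.430 h⁻¹)
    partner + target → over-reaction product (k = 0.120 M⁻¹ h⁻¹)

On this flask the partner yield comes to 11.7%, against my 11.1%. The neighbour flask, with 2.00 equiv of second substrate and its other charges as in this flask, reckons to the same 16.6%, and it gives 17.0%. The step from starting material and second substrate shifts this flask's peak very little. At 8.00 d that neighbour flask holds 93.7% as cross product and 1.96% as starting material.

The numbers in the tables are simulated from invented constants.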